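**Retrosynthetic overview** (carotenoid numbering)
- The strategy rests on ring A: the C3 and C6 hydroxyls sit on one face, 1,4 to each other across C4=C5. This is the footprint of singlet oxygen adding to a C3=C4–C5=C6 ring diene, followed by O–O reduction.
- C40 = ring A C15 dienal 13 + ring B C25 phosphonium salt 28 (Wittig, C11=C12). The C25 unit = ring B C15 salt 23 + C10 dialdehyde 24 (Wittig, C11'=C12').
- Ring A side chain: C7≡C8 from safranal by Corey–Fuchs; C8–C9 by palladium-catalysed alkyne–alkynoate addition; 7E by alkoxide-directed hydroalumination. Ring B: enol triflate of actinol plus Sonogashira coupling.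
- Ring order: no carbocycle is built (ring A from safranal, ring B from 4-oxoisophorone). The only ring closed is the 1,2-dioxine bridge in step 3, opened again in step 4.

Key step: step 3

Assumption: in step 5 the lipase is taken to treat the CH2–CMe2 flank of C3 as the large group, so the (3S,6R) enantiomer is acylated; if the preference is reversed, the (3S,6R) material is the unreacted alcohol, which step 6 converts to the same compound 8.

**Ring A (steps 1–10)**

Step 1
Reactants: 1 safranal
Product: 2 1-(2,2-dibromoethenyl)-2,6,6-trimethylcyclohexa-1,3-diene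
Conditions: CBr4, PPh3, Zn, CH2Cl2, 0 °C to rt
Reagents that add atoms: carbon tetrabromide, BrC(Br)(Br)Br
Why: Ramirez dibromo-olefination (first half of the Corey–Fuchs homologation) with Ph3P=CBr2 works on hindered cyclocitral-type enals, and Zn keeps acidic phosphonium bromides away from the diene.

Step 2
Reactants: 2 1-(2,2-dibromoethenyl)-2,6,6-trimethylcyclohexa-1,3-diene
Product: 4 trimethyl[(2,6,6-trimethylcyclohexa-1,3-dien-1-yl)ethynyl]silane, via lithium acetylide 3 (not isolated)
Conditions: n-BuLi (2.2 equiv), THF, −78 to 0 °C; then Me3SiCl, −78 °C to rt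
Reagents that add atoms: chlorotrimethylsilane, C[Si](C)(C)Cl
Why: Br/Li exchange and Fritsch–Buttenberg–Wiechell rearrangement (second half of Corey–Fuchs) give the lithium acetylide, which Me3SiCl silylates on carbon.

Step 3
Reactants: 4 trimethyl[(2,6,6-trimethylcyclohexa-1,3-dien-1-yl)ethynyl]silane
Product: 5 racemic trimethyl{[(1R*,4S*)-6,7,7-trimethyl-2,3-dioxabicyclo[2.2.2]oct-5-en-1-yl]ethynyl}silane (ring A 3,6-endoperoxide)
Conditions: O2, tetraphenylporphyrin (cat.), visible light, CH2Cl2, −20 °C
Reagents that add atoms: dioxygen, O=O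
Why: Sensitised singlet oxygen adds as a dienophile across the s-cis-locked C3=C4–C5=C6 diene of 4 in a concerted suprafacial [4+2] cycloaddition, the direct analogue of the α-terpinene-to-ascaridole photooxygenation of cyclohexa-1,3-dienes. The 1,2-dioxine ring (2,3-dioxabicyclo[2.2.2]oct-5-ene) closes by cycloaddition, the C3–O and C6–O bonds forming together and the C4=C5 alkene appearing in its final place. Both oxygens of one O2 molecule arrive on the same face, so the mechanism sets C3 and C6 cis to each other; the diene is achiral with enantiotopic faces, so 5 is racemic and the absolute configuration is fixed in step 5. The step needs the cycloaddition to beat the Schenck ene reaction at the C5 methyl and C2 methylene, and needs the alkyne to stay untouched. The ring-held cisoid diene favours [4+2], the linear silylalkyne is inert to singlet oxygen and adds little bulk at the quaternary-flanked C6 terminus, and no other electron-rich alkene is present.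

Step 4
Reactants: 5 racemic ring A 3,6-endoperoxide
Product: 6 racemic (1R*,4S*)-2,6,6-trimethyl-1-[(trimethylsilyl)ethynyl]cyclohex-2-ene-1,4-diol (cis-diol)
Conditions: thiourea, MeOH, 0 °C to rt
Reagents that add atoms: none
Why: Thiourea reduces only the O–O bond (peroxide reduction) under neutral conditions, so both C–O bonds keep their configuration and the cis-1,4-enediol results with alkene, alkyne and silane untouched.

Step 5
Reactants: 6 racemic cis-diol
Product: 7 (1S,4R)-4-hydroxy-3,5,5-trimethyl-4-[(trimethylsilyl)ethynyl]cyclohex-2-en-1-yl acetate ((3S,6R) series)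
Conditions: Burkholderia cepacia lipase (immobilised), vinyl acetate, t-BuOMe, 30 °C, stopped near half conversion; chromatographic separation from the unreacted antipode
Reagents that add atoms: vinyl acetate, C=COC(C)=O
Why: Lipase-catalysed kinetic resolution by irreversible transesterification, in which only the secondary C3–OH can be acylated and the enzyme is expected to take the (3S,6R) enantiomer, fixes the absolute configuration of C3 and with it of C6.

Step 6
Reactants: 7 (3S,6R)-monoacetate
Product: 8 (1S,4S)-1-ethynyl-2,6,6-trimethylcyclohex-2-ene-1,4-diol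
Conditions: K2CO3, MeOH, rt
Reagents that add atoms: none
Why: Methoxide-mediated transesterification removes the acetate and protodesilylation cleaves the C(sp)–Si bond in one operation, with neither stereocentre affected.

Step 7
Reactants: 8 (1S,4S)-1-ethynyl-2,6,6-trimethylcyclohex-2-ene-1,4-diol; 9 ethyl but-2-ynoate
Product: 10 ethyl (2E)-5-[(1R,4S)-1,4-dihydroxy-2,6,6-trimethylcyclohex-2-en-1-yl]-3-methylpent-2-en-4-ynoate
Conditions: Pd(OAc)2 (3 mol %), tris(2,6-dimethoxyphenyl)phosphine (3 mol %), THF, rt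
Reagents that add atoms: none
Why: Palladium-catalysed addition of a terminal alkyne C–H across an alkynoate (syn-carbopalladation by the alkynylpalladium species, then protonolysis) forms C8–C9 and places the alkynyl group trans to the ester, which is the 9E geometry.

Step 8
Reactants: 10 enynoate
Product: 11 (1R,4S)-1-[(3E)-5-hydroxy-3-methylpent-3-en-1-yn-1-yl]-2,6,6-trimethylcyclohex-2-ene-1,4-diol
Conditions: i-Bu2AlH (excess), CH2Cl2, −78 °C; aqueous potassium sodium tartrate
Reagents that add atoms: none
Why: i-Bu2AlH reduces the conjugated ester in 1,2-fashion (ester reduction) to the allylic alcohol at low temperature, leaving the enyne and both stereocentres unchanged.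

Step 9
Reactants: 11 enyne triol
Product: 12 (1R,4S)-1-[(1E,3E)-5-hydroxy-3-methylpenta-1,3-dien-1-yl]-2,6,6-trimethylcyclohex-2-ene-1,4-diol
Conditions: NaAlH2(OCH2CH2OMe)2, THF, 0 °C to rt; aqueous potassium sodium tartrate
Reagents that add atoms: none
Why: Alkoxide-directed trans-hydroalumination of the propargylic alkyne from the C6 alkoxide, followed by protonolysis, gives the 7E alkene at a temperature low enough that the C11 alkoxide should not trigger allene formation.

Step 10
Reactants: 12 diene triol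
Product: 13 (2E,4E)-5-[(1R,4S)-1,4-dihydroxy-2,6,6-trimethylcyclohex-2-en-1-yl]-3-methylpenta-2,4-dienal
Conditions: [Cu(MeCN)4]OTf (5 mol %), 2,2'-bipyridine, TEMPO, N-methylimidazole, air, MeCN, rt
Reagents that add atoms: none
Why: Copper/TEMPO aerobic alcohol oxidation is strongly selective for the unhindered primary allylic alcohol over the secondary C3–OH and runs under weakly basic conditions that spare the acid-labile tertiary bis-allylic C6–OH.

**Ring B and the C25 unit (steps 11–19)**

Step 11
Reactants: 14 4-oxoisophorone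
Product: 15 (6R)-2,2,6-trimethylcyclohexane-1,4-dione
Conditions: baker's yeast (Saccharomyces cerevisiae), sucrose, H2O, 30 °C
Reagents that add atoms: none
Why: Enzymatic reduction of the activated C=C of the enedione by fermenting yeast sets the methyl-bearing centre as (6R), which later relays its configuration to C4.

Step 12
Reactants: 15 (6R)-2,2,6-trimethylcyclohexane-1,4-dione
Product: 16 (4R,6R)-4-hydroxy-2,2,6-trimethylcyclohexan-1-one
Conditions: LiBH(s-Bu)3, THF, −78 °C
Reagents that add atoms: none
Why: Diastereoselective ketone reduction under steric approach control, in which the bulky hydride attacks the unhindered C4 carbonyl from the equatorial side away from the axial C2 methyl, gives the axial alcohol trans to the C6 methyl, i.e. (4R), while the flanked C1 carbonyl is left alone.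

Step 13
Reactants: 16 (4R,6R)-4-hydroxy-2,2,6-trimethylcyclohexan-1-one
Product: 17 (4R,6R)-2,2,6-trimethyl-4-[(triethylsilyl)oxy]cyclohexan-1-one
Conditions: Et3SiCl, imidazole, CH2Cl2, 0 °C to rt
Reagents that add atoms: chlorotriethylsilane, CC[Si](CC)(CC)Cl
Why: Silyl ether formation masks the hydroxyl for the enolate chemistry and is set up to fall off under the acidic methanol of step 16.

Step 14
Reactants: 17 triethylsilyl ether
Product: 19 (4R)-2,6,6-trimethyl-4-[(triethylsilyl)oxy]cyclohex-1-en-1-yl trifluoromethanesulfonate, via lithium enolate 18 (not isolated)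
Conditions: LiN(i-Pr)2, THF, −78 to 0 °C; then PhNTf2, 0 °C to rt
Reagents that add atoms: N-phenylbis(trifluoromethanesulfonimide), O=S(=O)(N(c1ccccc1)S(=O)(=O)C(F)(F)F)C(F)(F)F
Why: Deprotonation at C6, the only α-CH, and O-sulfonylation of the enolate (enol triflate formation) give the tetrasubstituted triflate, erasing the C6 centre on purpose and leaving C4 untouched.

Step 15
Reactants: 19 enol triflate; 20 (2E)-3-methylpent-2-en-4-yn-1-ol
Product: 21 (2E)-3-methyl-5-{(4R)-2,6,6-trimethyl-4-[(triethylsilyl)oxy]cyclohex-1-en-1-yl}pent-2-en-4-yn-1-ol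
Conditions: Pd(PPh3)4 (5 mol %), CuI (10 mol %), Et3N, DMF, rt to 50 °C
Reagents that add atoms: none
Why: Sonogashira coupling of the enol triflate with the terminal enynol forms the C6'–C7' bond and brings in the 9'E geometry unchanged from 20.

Step 16
Reactants: 21 silyl-protected C15 enynol
Product: 23 {(2E)-5-[(4R)-4-hydroxy-2,6,6-trimethylcyclohex-1-en-1-yl]-3-methylpent-2-en-4-yn-1-yl}triphenylphosphonium bromide, via enyne diol 22 (not isolated)
Conditions: PPh3·HBr, MeOH, rt
Reagents that add atoms: triphenylphosphine hydrobromide, [Br-].[PH+](c1ccccc1)(c1ccccc1)c1ccccc1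
Why: Acidic methanolysis removes the triethylsilyl ether and allylic substitution by PPh3 on the protonated primary allylic alcohol gives the phosphonium salt, while the homoallylic secondary hydroxyl does not ionise.

Step 17
Reactants: 23 C15 phosphonium bromide; 24 (2E,4E,6E)-2,7-dimethylocta-2,4,6-trienedial
Product: 26 (2E,4E,6E,8E,10E)-13-[(4R)-4-hydroxy-2,6,6-trimethylcyclohex-1-en-1-yl]-2,7,11-trimethyltrideca-2,4,6,8,10-pentaen-12-ynal, via phosphonium ylide 25 (not isolated)
Conditions: NaOMe, MeOH/CH2Cl2, 0 °C to rt, 24 in threefold excess; then EtOAc, 60 °C, dark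
Reagents that add atoms: none
Why: Wittig olefination of the semi-stabilised ylide with one aldehyde group of the excess dialdehyde forms C11'=C12', and gentle heating without iodine turns the 11'Z isomer into E while leaving 9'E next to the alkyne alone.

Step 18
Reactants: 26 C25 aldehyde
Product: 27 (2E,4E,6E,8E,10E)-13-[(4R)-4-hydroxy-2,6,6-trimethylcyclohex-1-en-1-yl]-2,7,11-trimethyltrideca-2,4,6,8,10-pentaen-12-yn-1-ol
Conditions: NaBH4, MeOH/THF, 0 °C
Reagents that add atoms: none
Why: Borohydride 1,2-reduction of a polyenal to the primary polyenyl alcohol is the same transformation as retinal to retinol.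

Step 19
Reactants: 27 C25 alcohol
Product: 28 {(2E,4E,6E,8E,10E)-13-[(4R)-4-hydroxy-2,6,6-trimethylcyclohex-1-en-1-yl]-2,7,11-trimethyltrideca-2,4,6,8,10-pentaen-12-yn-1-yl}triphenylphosphonium bromide
Conditions: PPh3·HBr, MeOH/CH2Cl2, 0 °C to rt
Reagents that add atoms: triphenylphosphine hydrobromide, [Br-].[PH+](c1ccccc1)(c1ccccc1)c1ccccc1
Why: Phosphonium salt formation from a polyenylic alcohol goes through the delocalised cation captured by PPh3 at the terminal carbon, as for retinol, and leaves the ring hydroxyl alone.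

**Final coupling (step 20)**

Step 20
Reactants: 28 C25 phosphonium bromide; 13 ring A dienal
Product: 30 target CNP0113828.1, all-E (3S,6R,3'R)-triol, via phosphonium ylide 29 (not isolated)
Conditions: NaOMe, MeOH/CH2Cl2, 0 °C to rt; then EtOAc, 60 °C, dark, argon; chromatography on base-deactivated silica
Reagents that add atoms: none
Why: Wittig olefination joins C11 to C12 with the free hydroxyls tolerated under NaOMe, mild heating equilibrates the new disubstituted bond from Z to E, and no stereocentre is touched.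

**Compound list**

1 | safranal (2,6,6-trimethylcyclohexa-1,3-diene-1-carbaldehyde) | CC1=C(C=O)C(C)(C)CC=C1 | starting material
2 | 1-(2,2-dibromoethenyl)-2,6,6-trimethylcyclohexa-1,3-diene | CC1=C(C=C(Br)Br)C(C)(C)CC=C1 | intermediate
3 | lithium (2,6,6-trimethylcyclohexa-1,3-dien-1-yl)acetylide | CC1=C(C#C[Li])C(C)(C)CC=C1 | intermediate (not isolated)
4 | trimethyl[(2,6,6-trimethylcyclohexa-1,3-dien-1-yl)ethynyl]silane | CC1=C(C#C[Si](C)(C)C)C(C)(C)CC=C1 | intermediate
5 | racemic trimethyl{[(1R*,4S*)-6,7,7-trimethyl-2,3-dioxabicyclo[2.2.2]oct-5-en-1-yl]ethynyl}silane; the (1R,4S) enantiomer, with C3 and C6 as in the target, is drawn | CC1=C[C@@H](O2)CC(C)(C)[C@]1(O2)C#C[Si](C)(C)C | intermediate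
6 | racemic (1R*,4S*)-2,6,6-trimethyl-1-[(trimethylsilyl)ethynyl]cyclohex-2-ene-1,4-diol (cis); the (1R,4S) enantiomer is drawn | CC1=C[C@@H](O)CC(C)(C)[C@]1(O)C#C[Si](C)(C)C | intermediate
7 | (1S,4R)-4-hydroxy-3,5,5-trimethyl-4-[(trimethylsilyl)ethynyl]cyclohex-2-en-1-yl acetate | CC1=C[C@@H](OC(C)=O)CC(C)(C)[C@]1(O)C#C[Si](C)(C)C | intermediate
8 | (1S,4S)-1-ethynyl-2,6,6-trimethylcyclohex-2-ene-1,4-diol (cis) | CC1=C[C@@H](O)CC(C)(C)[C@]1(O)C#C | intermediate
9 | ethyl but-2-ynoate | CC#CC(=O)OCC | starting material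
10 | ethyl (2E)-5-[(1R,4S)-1,4-dihydroxy-2,6,6-trimethylcyclohex-2-en-1-yl]-3-methylpent-2-en-4-ynoate | CC1=C[C@@H](O)CC(C)(C)[C@]1(O)C#C/C(C)=C/C(=O)OCC | intermediate
11 | (1R,4S)-1-[(3E)-5-hydroxy-3-methylpent-3-en-1-yn-1-yl]-2,6,6-trimethylcyclohex-2-ene-1,4-diol | CC1=C[C@@H](O)CC(C)(C)[C@]1(O)C#C/C(C)=C/CO | intermediate
12 | (1R,4S)-1-[(1E,3E)-5-hydroxy-3-methylpenta-1,3-dien-1-yl]-2,6,6-trimethylcyclohex-2-ene-1,4-diol | CC1=C[C@@H](O)CC(C)(C)[C@]1(O)/C=C/C(C)=C/CO | intermediate
13 | (2E,4E)-5-[(1R,4S)-1,4-dihydroxy-2,6,6-trimethylcyclohex-2-en-1-yl]-3-methylpenta-2,4-dienal | CC1=C[C@@H](O)CC(C)(C)[C@]1(O)/C=C/C(C)=C/C=O | intermediate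
14 | 4-oxoisophorone (2,6,6-trimethylcyclohex-2-ene-1,4-dione) | CC1=CC(=O)CC(C)(C)C1=O | starting material
15 | (6R)-2,2,6-trimethylcyclohexane-1,4-dione | C[C@@H]1CC(=O)CC(C)(C)C1=O | intermediate
16 | (4R,6R)-4-hydroxy-2,2,6-trimethylcyclohexan-1-one | C[C@@H]1C[C@@H](O)CC(C)(C)C1=O | intermediate
17 | (4R,6R)-2,2,6-trimethyl-4-[(triethylsilyl)oxy]cyclohexan-1-one | C[C@@H]1C[C@@H](O[Si](CC)(CC)CC)CC(C)(C)C1=O | intermediate
18 | lithium (4R)-2,6,6-trimethyl-4-[(triethylsilyl)oxy]cyclohex-1-en-1-olate | [Li]OC1=C(C)C[C@@H](O[Si](CC)(CC)CC)CC1(C)C | intermediate (not isolated)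
19 | (4R)-2,6,6-trimethyl-4-[(triethylsilyl)oxy]cyclohex-1-en-1-yl trifluoromethanesulfonate | FC(F)(F)S(=O)(=O)OC1=C(C)C[C@@H](O[Si](CC)(CC)CC)CC1(C)C | intermediate
20 | (2E)-3-methylpent-2-en-4-yn-1-ol | C#C/C(C)=C/CO | starting material
21 | (2E)-3-methyl-5-{(4R)-2,6,6-trimethyl-4-[(triethylsilyl)oxy]cyclohex-1-en-1-yl}pent-2-en-4-yn-1-ol | OC/C=C(\C)C#CC1=C(C)C[C@@H](O[Si](CC)(CC)CC)CC1(C)C | intermediate
22 | (1R)-4-[(3E)-5-hydroxy-3-methylpent-3-en-1-yn-1-yl]-3,5,5-trimethylcyclohex-3-en-1-ol | OC/C=C(\C)C#CC1=C(C)C[C@@H](O)CC1(C)C | intermediate (not isolated)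
23 | {(2E)-5-[(4R)-4-hydroxy-2,6,6-trimethylcyclohex-1-en-1-yl]-3-methylpent-2-en-4-yn-1-yl}triphenylphosphonium bromide | [Br-].c1ccc(cc1)[P+](c1ccccc1)(c1ccccc1)C/C=C(\C)C#CC1=C(C)C[C@@H](O)CC1(C)C | intermediate
24 | (2E,4E,6E)-2,7-dimethylocta-2,4,6-trienedial | O=C/C(C)=C/C=C/C=C(C)/C=O | starting material
25 | ylide of 23 | c1ccc(cc1)[P+](c1ccccc1)(c1ccccc1)[CH-]/C=C(\C)C#CC1=C(C)C[C@@H](O)CC1(C)C | intermediate (not isolated)
26 | (2E,4E,6E,8E,10E)-13-[(4R)-4-hydroxy-2,6,6-trimethylcyclohex-1-en-1-yl]-2,7,11-trimethyltrideca-2,4,6,8,10-pentaen-12-ynal | O=C/C(C)=C/C=C/C=C(C)/C=C/C=C(\C)C#CC1=C(C)C[C@@H](O)CC1(C)C | intermediate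
27 | (2E,4E,6E,8E,10E)-13-[(4R)-4-hydroxy-2,6,6-trimethylcyclohex-1-en-1-yl]-2,7,11-trimethyltrideca-2,4,6,8,10-pentaen-12-yn-1-ol | OC/C(C)=C/C=C/C=C(C)/C=C/C=C(\C)C#CC1=C(C)C[C@@H](O)CC1(C)C | intermediate
28 | {(2E,4E,6E,8E,10E)-13-[(4R)-4-hydroxy-2,6,6-trimethylcyclohex-1-en-1-yl]-2,7,11-trimethyltrideca-2,4,6,8,10-pentaen-12-yn-1-yl}triphenylphosphonium bromide | [Br-].c1ccc(cc1)[P+](c1ccccc1)(c1ccccc1)C/C(C)=C/C=C/C=C(C)/C=C/C=C(\C)C#CC1=C(C)C[C@@H](O)CC1(C)C | intermediate
29 | ylide of 28 | c1ccc(cc1)[P+](c1ccccc1)(c1ccccc1)[CH-]/C(C)=C/C=C/C=C(C)/C=C/C=C(\C)C#CC1=C(C)C[C@@H](O)CC1(C)C | intermediate (not isolated)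
30 | target CNP0113828.1, all-E (3S,6R,3'R)-triol | CC1=C[C@@H](O)CC(C)(C)[C@]1(O)/C=C/C(C)=C/C=C/C(C)=C/C=C/C=C(C)/C=C/C=C(\C)C#CC1=C(C)C[C@@H](O)CC1(C)C | target

**Step count**
- Total: 20 steps.
- Longest linear sequence: 11 steps (steps 1–10, then step 20, from safranal). The ring B branch is 10 steps (steps 11–19, then step 20).

**Steps most likely to fail**

1. Step 3. The ene pathway (allylic hydroperoxide formation at the C5 methyl or C2 methylene) may compete with the cycloaddition, addition at the quaternary-flanked C6 terminus may be slow, and the endoperoxide may rearrange before it is reduced.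

2. Step 5. The enzyme may discriminate poorly between the enantiomers because the two flanks of C3 differ little in size, or acylation may be too slow to stop cleanly at half conversion. Fallback, setting out from 6 and returning at 8: acylation of the C3–OH of both enantiomers with (1S)-camphanic chloride (pyridine, DMAP cat., CH2Cl2) gives two diastereomeric esters. These are the camphanate of the (3S,6R)-diol F1 and the camphanate of the (3R,6S)-diol F2, which are separated by crystallisation or chromatography. K2CO3 in MeOH on F1 cleaves the ester and the C–Si bond to give 8, and the route resumes at step 7.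

3. Step 9. Site control in the hydride step may be lost: the C11 alkoxide of the (E)-2-en-4-yn-1-ol unit can direct 1,4-hydride delivery toward an allene, and over-reduction is possible. Fallback, setting out from 10 and returning at 12: CrSO4 (divalent chromium) in aqueous DMF at rt reduces the propargylic alkyne of the ester by electron transfer and protonation to the E-alkene with no alkoxide at C11. This gives ethyl (2E,4E)-5-[(1R,4S)-1,4-dihydroxy-2,6,6-trimethylcyclohex-2-en-1-yl]-3-methylpenta-2,4-dienoate F3. i-Bu2AlH (CH2Cl2, −78 °C) then reduces the ester to triol 12, and the route resumes at step 10.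

**Further compounds**

F1 | step 5 | (1S,4R)-4-hydroxy-3,5,5-trimethyl-4-[(trimethylsilyl)ethynyl]cyclohex-2-en-1-yl (1S,4R)-4,7,7-trimethyl-3-oxo-2-oxabicyclo[2.2.1]heptane-1-carboxylate | CC1(C)[C@@]2(C)CC[C@]1(C(=O)O[C@@H]3C=C(C)[C@@](O)(C#C[Si](C)(C)C)C(C)(C)C3)OC2=O
F2 | step 5 | (1R,4S)-4-hydroxy-3,5,5-trimethyl-4-[(trimethylsilyl)ethynyl]cyclohex-2-en-1-yl (1S,4R)-4,7,7-trimethyl-3-oxo-2-oxabicyclo[2.2.1]heptane-1-carboxylate | CC1(C)[C@@]2(C)CC[C@]1(C(=O)O[C@H]3C=C(C)[C@](O)(C#C[Si](C)(C)C)C(C)(C)C3)OC2=O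
F3 | step 9 | ethyl (2E,4E)-5-[(1R,4S)-1,4-dihydroxy-2,6,6-trimethylcyclohex-2-en-1-yl]-3-methylpenta-2,4-dienoate | CC1=C[C@@H](O)CC(C)(C)[C@]1(O)/C=C/C(C)=C/C(=O)OCC
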